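A direct plan would prenylate 4-hydroxybenzaldehyde twice at its ortho carbons to the bis-prenyl phenol A1, cleave one prenyl group oxidatively and dehydrate the lactol to the benzofuran aldehyde A2, condense A2 with phloroacetophenone to the chalcone A3, and close ring C by an enantioselective oxa-Michael addition.
Its weakest operations would be three.
The double C-alkylation of a phenoxide would compete with O-alkylation and stop partly at the mono-prenyl stage, so the opening step would be low-yielding for little gain in complexity.
The cleavage of one of two equivalent prenyl groups would be controlled by nothing but stoichiometry, so the furan closure would rest on a statistical event and at best half of the material would go forward.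
The final O1–C2 closure would set the only stereocentre last, on the most precious compound, by a reversible conjugate addition of a 2′,6′-dihydroxychalcone for which catalyst control has no close precedent, and the product could racemise through the same retro-Michael path.

**Plan of the new route** (benzofuran locants are primed)
Retrosynthesis: the C2–C5′ bond is cut first, giving the flat chromone 16 (rings A and C) and the arylboronic acid 13; in 13 the furan is cut at O1′–C2′ and C3a′–C3′ (alkyne on a former C–I bond), and the prenyl group at C7′–CH2 ([3,3] shift from oxygen).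
Ring order: ring C is present from the start (5,7-dihydroxychromone), the furan ring is closed in step 3, and the last skeletal bond joins the two halves without closing a ring.
Enabling features: C2 is both the β-carbon of the O1–C2=C3–C4=O unit of ring C in its oxidised form and the carbon that carries ring B, so one irreversible C–C bond formation sets the only stereocentre. O1′ lies between C7′ (prenyl) and C7a′ and is para to C5′, so ring B is a para-substituted phenol whose oxygen can first deliver the prenyl group to C7′ and then close the furan onto C3a′.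
The weak points do not arise: no phenoxide is C-alkylated (Claisen rearrangement instead), the two ortho carbons of ring B differ from the first compound on (H against I), and the stereocentre comes from ligand-controlled aryl transfer to C2, not from a reversible O–C closure.

Key step: step 6

Remark: it is assumed that the (S)-configured biaryl diphosphine transfers the aryl group to the same face of the chromone as of a simple cyclic enone (the Re face of C2, giving 2S); a trial with phenylboronic acid on 16 would confirm the sense before 13 is committed.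

**Step 1**
Reactants: 1 4-bromo-2-iodophenol; 2 3-chloro-3-methylbut-1-yne
Product: 3 4-bromo-2-iodo-1-[(2-methylbut-3-yn-2-yl)oxy]benzene
Conditions: 2 (1.3 equiv), DBU (1.5 equiv), CuCl2·2H2O (1 mol %), MeCN, 0 °C
Reagents that add atoms: none
Why: Copper-catalysed propargylic substitution (O-propargylation of a phenol by a tertiary propargylic chloride through a copper acetylide) should alkylate the hindered, fairly acidic phenol only at oxygen under conditions mild enough for the C–I bond; no stereocentre is formed.

**Step 2**
Reactants: 3 4-bromo-2-iodo-1-[(2-methylbut-3-yn-2-yl)oxy]benzene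
Product: 6 4-bromo-2-iodo-6-(3-methylbut-2-en-1-yl)phenol, via dimethylallyl ether 4 (not isolated), via dienone 5 (not isolated)
Conditions: H2 (1 atm), 5 % Pd/CaCO3 poisoned with Pb(OAc)2, quinoline, EtOAc, rt (stopped after 1 equiv H2); filter; xylene, 130 °C
Reagents that add atoms: none
Why: Semi-hydrogenation of the terminal alkyne over the poisoned catalyst gives the 1,1-dimethylallyl ether 4, whose aromatic Claisen rearrangement ([3,3]-sigmatropic shift, then enolisation of dienone 5) can end only at C6, the one ortho carbon that bears hydrogen, so the prenyl group arrives next to the oxygen with its linear connectivity; no stereocentre remains.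

**Step 3**
Reactants: 6 4-bromo-2-iodo-6-(3-methylbut-2-en-1-yl)phenol; 7 ethynyltrimethylsilane
Product: 10 5-bromo-7-(3-methylbut-2-en-1-yl)-1-benzofuran, via silylalkyne 8 (not isolated), via ethynylphenol 9 (not isolated)
Conditions: 7 (1.3 equiv), PdCl2(PPh3)2 (2 mol %), CuI (4 mol %), Et3N/THF 1:1, rt; then K2CO3 (2 equiv), MeOH, 60 °C
Reagents that add atoms: none
Why: Sonogashira coupling should take place at the C–I bond at room temperature and leave C–Br untouched, after which methanolysis of the C–Si bond and copper-assisted 5-endo-dig addition of the phenoxide to the ethynyl group (alkyne hydroalkoxylation) close the furan at the site fixed by the iodide; no stereocentre is formed.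

**Step 4**
Reactants: 10 5-bromo-7-(3-methylbut-2-en-1-yl)-1-benzofuran
Product: 13 [7-(3-methylbut-2-en-1-yl)-1-benzofuran-5-yl]boronic acid, via aryllithium 11 (not isolated), via lithium triisopropoxyborate 12 (not isolated)
Conditions: B(OiPr)3 (1.5 equiv), then n-BuLi (1.15 equiv, added last), THF/PhMe 1:4, −78 → −20 °C; aq HCl to pH 5
Reagents that add atoms: triisopropyl borate, CC(C)OB(OC(C)C)OC(C)C; water, O
Why: Bromine–lithium exchange with the borate already present (in-situ quench) is faster than deprotonation at C2′ of the furan, the aryllithium is trapped at once as the ate complex, and mild acid hydrolysis gives the boronic acid (lithiation–borylation).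

**Step 5**
Reactants: 14 5,7-dihydroxy-4H-chromen-4-one
Product: 16 5,7-bis(methoxymethoxy)-4H-chromen-4-one, via mono-MOM chromone 15 (not isolated)
Conditions: NaH (2.6 equiv), DMF, 0 °C; MOMCl (2.8 equiv), 0 °C → rt
Reagents that add atoms: chloromethyl methyl ether, COCCl
Why: Williamson etherification of the bis-phenoxide with MOMCl masks both phenols, the chelated 5-OH included, as acetals that survive the aqueous base of step 6 and leave under mild acid; the chromone has no stereocentre.

**Step 6**
Reactants: 16 5,7-bis(methoxymethoxy)-4H-chromen-4-one; 13 [7-(3-methylbut-2-en-1-yl)-1-benzofuran-5-yl]boronic acid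
Product: 17 (2S)-5,7-bis(methoxymethoxy)-2-[7-(3-methylbut-2-en-1-yl)-1-benzofuran-5-yl]-2,3-dihydro-4H-chromen-4-one
Conditions: 13 (1.5 equiv), [RhCl(C2H4)2]2 (1.5 mol %), (S)-MeO-F12-BIPHEP [(S)-2,2′-bis{bis(3,4,5-trifluorophenyl)phosphino}-6,6′-dimethoxy-1,1′-biphenyl] (3.3 mol %), KOH (0.2 equiv), degassed CH2Cl2/H2O 10:1, 25 °C
Reagents that add atoms: none
Why: The arylboronic acid transmetalates to the hydroxo complex of monovalent rhodium, the chromone C2=C3 bond inserts into the Rh–aryl bond in the enantio-determining step to give a rhodium enolate (oxa-π-allyl), and water hydrolyses it to the ketone and returns Rh–OH (Hayashi–Miyaura reaction; the closest known reaction type is the rhodium-catalysed asymmetric 1,4-addition of arylboronic acids to chromones with electron-poor biaryl diphosphines). No ring is closed: ring C is already present and the step forms the C2–C5′ bond that joins the two halves. The only stereocentre, C2, is set by the ligand, whose (S)-configured biaryl backbone is expected to place the aryl group on the Re face of C2, the same spatial sense in which (S)-biaryl diphosphines give (S)-3-arylcyclohexanones, and this corresponds to 2S. The step needs 1,4- over 1,2-addition and must leave the prenyl and furan double bonds alone: C2 is the only β-position, the 5-O-MOM group peri to C4=O shields the ketone of the product against a second aryl transfer at 25 °C, and unactivated or aromatic C=C bonds do not insert into Rh–aryl. Because the C–C bond is formed irreversibly and neither a free phenol nor a strong base is present, the centre cannot be lost by ring opening as it can after an oxa-Michael closure.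

**Step 7**
Reactants: 17 (2S)-5,7-bis(methoxymethoxy)-2-[7-(3-methylbut-2-en-1-yl)-1-benzofuran-5-yl]-2,3-dihydro-4H-chromen-4-one
Product: 19 (2S)-5,7-dihydroxy-2-[7-(3-methylbut-2-en-1-yl)-1-benzofuran-5-yl]-2,3-dihydro-4H-chromen-4-one, via 7-MOM flavanone 18 (not isolated)
Conditions: 3 M aq HCl/MeOH/THF 1:6:2, 45 °C; NaHCO3 to pH 6 at 0 °C; chromatography on silica
Reagents that add atoms: none
Why: Acid-catalysed acetal cleavage in methanol (MOM deprotection) removes first the 5-O-MOM group, assisted by the peri carbonyl, then the 7-O-MOM group, while C2 keeps its configuration because no base is present to open ring C and the prenyl group has no neighbouring hydroxyl with which to cyclise.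

**Compound list**

1 | 4-bromo-2-iodophenol | Oc1ccc(Br)cc1I | starting material
2 | 3-chloro-3-methylbut-1-yne | C#CC(C)(C)Cl | starting material
3 | 4-bromo-2-iodo-1-[(2-methylbut-3-yn-2-yl)oxy]benzene | C#CC(C)(C)Oc1ccc(Br)cc1I | intermediate
4 | 4-bromo-2-iodo-1-[(2-methylbut-3-en-2-yl)oxy]benzene (1,1-dimethylallyl ether; not isolated) | C=CC(C)(C)Oc1ccc(Br)cc1I | intermediate
5 | 4-bromo-2-iodo-6-(3-methylbut-2-en-1-yl)cyclohexa-2,4-dien-1-one (Claisen dienone; racemic; not isolated) | CC(C)=CCC1C=C(Br)C=C(I)C1=O | intermediate
6 | 4-bromo-2-iodo-6-(3-methylbut-2-en-1-yl)phenol | CC(C)=CCc1cc(Br)cc(I)c1O | intermediate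
7 | ethynyltrimethylsilane | C#C[Si](C)(C)C | starting material
8 | 4-bromo-2-(3-methylbut-2-en-1-yl)-6-[(trimethylsilyl)ethynyl]phenol (not isolated) | CC(C)=CCc1cc(Br)cc(C#C[Si](C)(C)C)c1O | intermediate
9 | 4-bromo-2-ethynyl-6-(3-methylbut-2-en-1-yl)phenol (not isolated) | CC(C)=CCc1cc(Br)cc(C#C)c1O | intermediate
10 | 5-bromo-7-(3-methylbut-2-en-1-yl)-1-benzofuran | CC(C)=CCc1cc(Br)cc2ccoc12 | intermediate
11 | [7-(3-methylbut-2-en-1-yl)-1-benzofuran-5-yl]lithium (not isolated) | [Li]c1cc(CC=C(C)C)c2occc2c1 | intermediate
12 | lithium triisopropoxy[7-(3-methylbut-2-en-1-yl)-1-benzofuran-5-yl]borate (not isolated) | [Li+].CC(C)O[B-](OC(C)C)(OC(C)C)c1cc(CC=C(C)C)c2occc2c1 | intermediate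
13 | [7-(3-methylbut-2-en-1-yl)-1-benzofuran-5-yl]boronic acid | CC(C)=CCc1cc(B(O)O)cc2ccoc12 | intermediate
14 | 5,7-dihydroxy-4H-chromen-4-one | O=c1ccoc2cc(O)cc(O)c12 | starting material
15 | 5-hydroxy-7-(methoxymethoxy)-4H-chromen-4-one (not isolated) | COCOc1cc(O)c2c(c1)occc2=O | intermediate
16 | 5,7-bis(methoxymethoxy)-4H-chromen-4-one | COCOc1cc(OCOC)c2c(c1)occc2=O | intermediate
17 | (2S)-5,7-bis(methoxymethoxy)-2-[7-(3-methylbut-2-en-1-yl)-1-benzofuran-5-yl]-2,3-dihydro-4H-chromen-4-one | CC(C)=CCc1cc([C@@H]2CC(=O)c3c(OCOC)cc(OCOC)cc3O2)cc2ccoc12 | intermediate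
18 | (2S)-5-hydroxy-7-(methoxymethoxy)-2-[7-(3-methylbut-2-en-1-yl)-1-benzofuran-5-yl]-2,3-dihydro-4H-chromen-4-one (not isolated) | CC(C)=CCc1cc([C@@H]2CC(=O)c3c(O)cc(OCOC)cc3O2)cc2ccoc12 | intermediate
19 | (2S)-5,7-dihydroxy-2-[7-(3-methylbut-2-en-1-yl)-1-benzofuran-5-yl]-2,3-dihydro-4H-chromen-4-one | CC(C)=CCc1cc([C@@H]2CC(=O)c3c(O)cc(O)cc3O2)cc2ccoc12 | target

**Step count and risks**

Total steps: 7. Longest linear sequence: 6 (steps 1, 2, 3, 4, 6, 7); step 5 prepares the second fragment.

Step 6. Insertion of the electron-rich 5,7-dialkoxychromone may be slower than protodeboronation of 13, or the facial selectivity may be insufficient. The fallback sets out from 16 and 13 and joins them without ligand control ([Rh(OH)(cod)]2, KOH, dioxane/H2O, 50 °C) to racemic 5,7-bis(methoxymethoxy)-2-[7-(3-methylbut-2-en-1-yl)-1-benzofuran-5-yl]-2,3-dihydro-4H-chromen-4-one F1. Kinetic resolution by asymmetric transfer hydrogenation (Cp*RhCl[(R,R)-TsDPEN], HCO2H/Et3N, EtOAc, rt, stopped near half conversion) should then reduce the 2R ketone. The (R,R) catalyst gives 4R alcohols from aryl ketones and is matched with hydride approach trans to the aryl group of the 2R ketone, so the product should be the cis alcohol (2R,4R)-5,7-bis(methoxymethoxy)-2-[7-(3-methylbut-2-en-1-yl)-1-benzofuran-5-yl]-3,4-dihydro-2H-chromen-4-ol F2. The 2S ketone should remain; it is separated on silica and the route is rejoined at 17.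

Step 2. Hydrogenolysis of the C–I bond or over-reduction may accompany the semi-hydrogenation, and the tertiary ether may fragment with loss of isoprene instead of rearranging. The fallback sets out from 1: O-allylation (allyl bromide, K2CO3, acetone) to 1-(allyloxy)-4-bromo-2-iodobenzene F3, then aromatic Claisen rearrangement (N,N-diethylaniline, 190 °C) to 2-allyl-4-bromo-6-iodophenol F4. Cross-metathesis with 2-methylbut-2-ene (second-generation Grubbs catalyst RuCl2(=CHPh)(PCy3)(H2IMes), CH2Cl2, 40 °C) turns allyl into prenyl and comes back to the route at 6; no hydrogenation and no tertiary ether are involved.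

Step 4. Deprotonation at C2′ may compete with bromine–lithium exchange, or the boronic acid may protodeboronate during the acidic work-up. The fallback sets out from 10: Miyaura borylation (B2pin2, PdCl2(dppf), KOAc, dioxane, 85 °C) to 4,4,5,5-tetramethyl-2-[7-(3-methylbut-2-en-1-yl)-1-benzofuran-5-yl]-1,3,2-dioxaborolane F5. Transesterification with diethanolamine (Et2O, rt) gives crystalline 2-[7-(3-methylbut-2-en-1-yl)-1-benzofuran-5-yl]-1,3,6,2-dioxazaborocane F6, and hydrolysis with dilute aqueous HCl comes back to the route at 13; no organolithium is formed.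

**Further compounds**

F1 | step 6 | 5,7-bis(methoxymethoxy)-2-[7-(3-methylbut-2-en-1-yl)-1-benzofuran-5-yl]-2,3-dihydro-4H-chromen-4-one (racemic) | CC(C)=CCc1cc(C2CC(=O)c3c(OCOC)cc(OCOC)cc3O2)cc2ccoc12
F2 | step 6 | (2R,4R)-5,7-bis(methoxymethoxy)-2-[7-(3-methylbut-2-en-1-yl)-1-benzofuran-5-yl]-3,4-dihydro-2H-chromen-4-ol | CC(C)=CCc1cc([C@H]2C[C@@H](O)c3c(OCOC)cc(OCOC)cc3O2)cc2ccoc12
F3 | step 2 | 1-(allyloxy)-4-bromo-2-iodobenzene | C=CCOc1ccc(Br)cc1I
F4 | step 2 | 2-allyl-4-bromo-6-iodophenol | C=CCc1cc(Br)cc(I)c1O
F5 | step 4 | 4,4,5,5-tetramethyl-2-[7-(3-methylbut-2-en-1-yl)-1-benzofuran-5-yl]-1,3,2-dioxaborolane | CC(C)=CCc1cc(B2OC(C)(C)C(C)(C)O2)cc2ccoc12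
F6 | step 4 | 2-[7-(3-methylbut-2-en-1-yl)-1-benzofuran-5-yl]-1,3,6,2-dioxazaborocane | CC(C)=CCc1cc(B2OCCNCCO2)cc2ccoc12
A1 | direct plan | 4-hydroxy-3,5-bis(3-methylbut-2-en-1-yl)benzaldehyde | CC(C)=CCc1cc(C=O)cc(CC=C(C)C)c1O
A2 | direct plan | 7-(3-methylbut-2-en-1-yl)-1-benzofuran-5-carbaldehyde | CC(C)=CCc1cc(C=O)cc2ccoc12
A3 | direct plan | (E)-3-[7-(3-methylbut-2-en-1-yl)-1-benzofuran-5-yl]-1-(2,4,6-trihydroxyphenyl)prop-2-en-1-one | CC(C)=CCc1cc(/C=C/C(=O)c2c(O)cc(O)cc2O)cc2ccoc12
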